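**Retrosynthetic overview**

1. The target (ring atoms numbered as in its name: C1 carries CH2OH, C4 the side chain and the only stereocentre, C7 and C11 the methyl groups) has one ring, the 14-membered carbocycle, closed last but one by forming the C12–C13 single bond.
2. Enabling feature: the ring holds the 1,5-diene C2=C1–C14–C13–C12=C11, so C13 is a homoallylic CH2 bonded to the unsubstituted vinylic carbon C12 of the Z-trisubstituted C11=C12 alkene. This homoallyl–alkenyl bond is made by a stereoretentive intramolecular Negishi coupling of a linear bis-iodide (primary C13–I, (Z)-alkenyl C12–I), which closes the ring, completes the skeleton and fixes the 1,5-diene in one operation.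
3. The linear precursor already carries every stereo element: (E)-C1=C2 with C13, C14 and the CH2OH carbon from one Wittig reaction with a butyrolactone ylide (temporary lactone ring, later opened); (Z)-C11=C12–I from syn-carbocupration of propyne; (E)-C7=C8 from Zr-catalysed syn-carboalumination of a terminal alkyne and ethylene oxide.
4. C4 and its 6-methylhepta-1,5-dien-2-yl arm come from (R)-limonene (allylic lithiation/allylation, cross-metathesis); ozonolysis of its ring alkene gives the C2 aldehyde (masked as acetal) and the C7 methyl ketone.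
5. Ring events in order: cyclohexene opened (step 2), butyrolactone attached (step 9) and opened (step 10), 14-membered ring closed (step 12), ester reduced to CH2OH (step 13).

Key step: step 12

Remark: besides (R)-limonene, all carbon is brought in by reagents taken as purchasable (allyl bromide, 2-methyl-2-butene, AlMe3, ethylene oxide, propyne, 3-(triphenylphosphoranylidene)oxolan-2-one).

**Route**

Step 1
Reactants: 1 (R)-(+)-limonene
Product: 3 (4R)-4-(hexa-1,5-dien-2-yl)-1-methylcyclohex-1-ene, via allyllithium 2 (not isolated)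
Conditions: n-BuLi, TMEDA, rt, 24 h (1 in excess); allyl bromide, THF, −78 °C → rt
Reagents that add atoms: allyl bromide, C=CCBr
Why: Allylic lithiation of limonene with n-BuLi/TMEDA is known to occur at the isopropenyl methyl group, the resulting 2-substituted allyllithium has two equivalent CH2 termini so that allylation can give only one constitution, and the C4 stereocentre is not touched and is carried unchanged into the target.

Step 2
Reactants: 3 (4R)-4-(hexa-1,5-dien-2-yl)-1-methylcyclohex-1-ene
Product: 5 (5R)-5-(hexa-1,5-dien-2-yl)-7,7-dimethoxyheptan-2-one, via keto aldehyde 4 (not isolated)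
Conditions: O3, CH2Cl2/MeOH, −78 °C (Sudan Red 7B end point); Me2S, −78 °C → rt; p-TsOH (cat.), rt; NaHCO3
Reagents that add atoms: ozone, [O-][O+]=O; methanol, CO
Why: Ozonolysis with reductive work-up should cleave the electron-rich trisubstituted ring alkene ahead of the 1,1-disubstituted and monosubstituted alkenes, and acid-catalysed acetalisation in methanol is selective for the aldehyde over the methyl ketone, so the two carbonyl groups emerge differentiated.

Step 3
Reactants: 5 (5R)-5-(hexa-1,5-dien-2-yl)-7,7-dimethoxyheptan-2-one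
Product: 6 (5R)-7,7-dimethoxy-5-(6-methylhepta-1,5-dien-2-yl)heptan-2-one
Conditions: 2-methyl-2-butene (excess), second-generation Grubbs catalyst RuCl2(=CHPh)(PCy3)(SIMes) (3 mol %), CH2Cl2, 40 °C
Reagents that add atoms: 2-methyl-2-butene, CC=C(C)C
Why: Olefin cross-metathesis of a monosubstituted alkene with 2-methyl-2-butene is a standard way to install a prenyl-type isopropylidene terminus, and the hindered 1,1-disubstituted alkene, the ketone and the acetal should not interfere.

Step 4
Reactants: 6 (5R)-7,7-dimethoxy-5-(6-methylhepta-1,5-dien-2-yl)heptan-2-one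
Product: 8 (5R)-7,7-dimethoxy-5-(6-methylhepta-1,5-dien-2-yl)hept-1-yne, via enol phosphate 7 (not isolated)
Conditions: LDA (1.1 equiv), THF, −78 °C; ClP(O)(OEt)2; LDA (2.3 equiv), −78 °C → rt; aq. NH4Cl
Reagents that add atoms: none
Why: Kinetic enolisation of the methyl ketone on the methyl side, O-phosphorylation and LDA-induced elimination of the enol phosphate is an established conversion of methyl ketones into terminal alkynes, and acetal and alkenes are inert to the amide base.

Step 5
Reactants: 8 (5R)-7,7-dimethoxy-5-(6-methylhepta-1,5-dien-2-yl)hept-1-yne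
Product: 11 (3E,7R)-9,9-dimethoxy-4-methyl-7-(6-methylhepta-1,5-dien-2-yl)non-3-en-1-ol, via alkenylalane 9 (not isolated), via lithium alanate 10 (not isolated)
Conditions: AlMe3 (3 equiv), Cp2ZrCl2 (20 mol %), H2O (1.5 equiv), CH2Cl2, −23 °C; volatiles removed; n-BuLi, THF, −78 °C; ethylene oxide, −78 → 0 °C; aq. KNaC4H4O6
Reagents that add atoms: trimethylaluminium, C[Al](C)C; ethylene oxide, C1CO1
Why: Zirconium-catalysed carboalumination (Negishi carboalumination) adds methyl and aluminium syn across the terminal alkyne with aluminium on the terminal carbon, and the derived alanate opens ethylene oxide with retention at the alkenyl carbon, so the (E)-trisubstituted homoallylic alcohol is expected, the water-accelerated low-temperature variant being chosen to spare the dimethyl acetal.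

Step 6
Reactants: 11 (3E,7R)-9,9-dimethoxy-4-methyl-7-(6-methylhepta-1,5-dien-2-yl)non-3-en-1-ol
Product: 12 (3E,7R)-1-bromo-9,9-dimethoxy-4-methyl-7-(6-methylhepta-1,5-dien-2-yl)non-3-ene
Conditions: CBr4, PPh3, 2,6-lutidine, CH2Cl2, 0 °C
Reagents that add atoms: carbon tetrabromide, BrC(Br)(Br)Br
Why: The Appel reaction converts the primary alcohol into the bromide under nearly neutral buffered conditions that leave the acetal and all alkenes untouched.

Step 7
Reactants: 12 (3E,7R)-1-bromo-9,9-dimethoxy-4-methyl-7-(6-methylhepta-1,5-dien-2-yl)non-3-ene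
Product: 16 (1Z,5E,9R)-1-iodo-11,11-dimethoxy-2,6-dimethyl-9-(6-methylhepta-1,5-dien-2-yl)undeca-1,5-diene, via Grignard reagent 13 (not isolated), via alkylcopper 14 (not isolated), via alkenylcopper 15 (not isolated)
Conditions: Mg, Et2O, rt; CuBr·SMe2 (1 equiv), Et2O/Me2S, −45 °C; propyne, −25 °C; I2, THF, −50 → 0 °C
Reagents that add atoms: propyne, CC#C; iodine, I-I
Why: Carbocupration of propyne by an alkylcopper–magnesium bromide reagent (Normant carbocupration) is a syn addition that puts the alkyl group on the methyl-bearing carbon and copper on the terminal carbon, and iodinolysis with retention should therefore give the (Z)-1-iodo-2-methylalkene with iodine cis to the chain.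

Step 8
Reactants: 16 (1Z,5E,9R)-1-iodo-11,11-dimethoxy-2,6-dimethyl-9-(6-methylhepta-1,5-dien-2-yl)undeca-1,5-diene
Product: 17 (3R,6E,10Z)-11-iodo-6,10-dimethyl-3-(6-methylhepta-1,5-dien-2-yl)undeca-6,10-dienal
Conditions: PPTS (cat.), acetone/H2O, 50 °C
Reagents that add atoms: water, O
Why: Mild acid-catalysed hydrolysis of the dimethyl acetal should free the aldehyde without isomerising the alkenyl iodide and without the carbonyl-ene closure that this citronellal-like aldehyde would undergo only with stronger or Lewis acids.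

Step 9
Reactants: 17 (3R,6E,10Z)-11-iodo-6,10-dimethyl-3-(6-methylhepta-1,5-dien-2-yl)undeca-6,10-dienal
Product: 18 (3E)-3-[(3R,6E,10Z)-11-iodo-6,10-dimethyl-3-(6-methylhepta-1,5-dien-2-yl)undeca-6,10-dien-1-ylidene]oxolan-2-one
Conditions: 3-(triphenylphosphoranylidene)oxolan-2-one (1.3 equiv), toluene, 80 °C
Reagents that add atoms: 3-(triphenylphosphoranylidene)oxolan-2-one, O=C1OCCC1=P(c1ccccc1)(c1ccccc1)c1ccccc1
Why: The Wittig reaction of the lactone-stabilised ylide with the aldehyde should give mainly the (E)-alkylidene lactone, carbonyl trans to the chain, which is the C1=C2 geometry of the target, and the temporary five-membered lactone delivers C13, C14, C1 and the CH2OH carbon in one reagent.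

Step 10
Reactants: 18 (3E)-3-[(3R,6E,10Z)-11-iodo-6,10-dimethyl-3-(6-methylhepta-1,5-dien-2-yl)undeca-6,10-dien-1-ylidene]oxolan-2-one
Product: 20 methyl (2E,5R,8E,12Z)-2-(2-hydroxyethyl)-13-iodo-8,12-dimethyl-5-(6-methylhepta-1,5-dien-2-yl)trideca-2,8,12-trienoate, via potassium carboxylate 19 (not isolated)
Conditions: KOH (1.05 equiv), THF/H2O, rt; evaporation; MeI, DMF, rt
Reagents that add atoms: potassium hydroxide, [K+].[OH-]; iodomethane, IC
Why: Saponification of the lactone followed by O-alkylation of the potassium carboxylate with iodomethane in DMF (carboxylate alkylation) should give the open hydroxy ester under neutral conditions that avoid relactonisation, and leaves C13 as a free alcohol while the future CH2OH carbon stays an ester.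

Step 11
Reactants: 20 methyl (2E,5R,8E,12Z)-2-(2-hydroxyethyl)-13-iodo-8,12-dimethyl-5-(6-methylhepta-1,5-dien-2-yl)trideca-2,8,12-trienoate
Product: 21 methyl (2E,5R,8E,12Z)-13-iodo-2-(2-iodoethyl)-8,12-dimethyl-5-(6-methylhepta-1,5-dien-2-yl)trideca-2,8,12-trienoate
Conditions: I2, PPh3, imidazole, CH2Cl2, 0 °C
Reagents that add atoms: iodine, I-I
Why: Iodination of the primary alcohol under Appel conditions (PPh3, I2, imidazole) is fast at 0 °C and should outrun relactonisation to give the primary iodide.

Step 12
Reactants: 21 methyl (2E,5R,8E,12Z)-13-iodo-2-(2-iodoethyl)-8,12-dimethyl-5-(6-methylhepta-1,5-dien-2-yl)trideca-2,8,12-trienoate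
Product: 23 methyl (1E,4R,7E,11Z)-7,11-dimethyl-4-(6-methylhepta-1,5-dien-2-yl)cyclotetradeca-1,7,11-triene-1-carboxylate, via homoallylzinc iodide 22 (not isolated)
Conditions: Zn dust (activated with BrCH2CH2Br and Me3SiCl), THF, 35 °C; solution of 22 added over 12 h to PdCl2(DPEphos) (10 mol %), THF, 50 °C, final 2 mM
Reagents that add atoms: none
Why: Zinc inserts only into the primary C13–I bond (the alkenyl C12–I bond is inert to zinc dust at this temperature) to give homoallylzinc iodide 22; zerovalent palladium, formed from PdCl2(DPEphos) by the organozinc, then adds oxidatively to the (Z)-alkenyl C12–I bond with retention, the tethered alkylzinc transmetalates and reductive elimination forms C12–C13. The closest known reaction type is the palladium-catalysed Negishi alkenyl–homoallyl coupling used to assemble the 1,5-diene units of isoprenoids with retention of alkene geometry, run here intramolecularly in the manner of macrocyclic B-alkyl Suzuki–Miyaura closures. The 14-membered ring closes end to end by C(sp3)–C(sp2) reductive elimination from a 15-membered alkyl(alkenyl)palladacycle, and no small ring is involved. No stereocentre is created: the 11Z geometry is controlled by the configuration of the alkenyl iodide set in step 7, while the 1E and 7E alkenes and the C4 centre are spectators. The step needs ring closure to outrun intermolecular coupling and reductive elimination to outrun β-hydride elimination toward the conjugated dienoate; slow addition of preformed 22 to the catalyst at high dilution, the three trisubstituted alkenes that restrict the chain, and the wide-bite-angle ligand DPEphos should secure this, and the ester is inert to the organozinc.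

Step 13
Reactants: 23 methyl (1E,4R,7E,11Z)-7,11-dimethyl-4-(6-methylhepta-1,5-dien-2-yl)cyclotetradeca-1,7,11-triene-1-carboxylate
Product: 24 [(1E,4R,7E,11Z)-7,11-dimethyl-4-(6-methylhepta-1,5-dien-2-yl)cyclotetradeca-1,7,11-trien-1-yl]methanol
Conditions: DIBAL-H (i-Bu2AlH, 3 equiv), CH2Cl2, −78 °C; aq. KNaC4H4O6
Reagents that add atoms: none
Why: DIBAL-H reduces the α,β-unsaturated methyl ester in a 1,2 sense to the allylic alcohol at low temperature without touching the unactivated alkenes, so the target is expected with all stereo elements already in place.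

**Compound list**

1 | (R)-(+)-limonene, (4R)-1-methyl-4-(prop-1-en-2-yl)cyclohex-1-ene | CC1=CC[C@@H](CC1)C(C)=C | starting material
2 | {2-[(1R)-4-methylcyclohex-3-en-1-yl]prop-2-en-1-yl}lithium | CC1=CC[C@@H](CC1)C(=C)C[Li] | intermediate
3 | (4R)-4-(hexa-1,5-dien-2-yl)-1-methylcyclohex-1-ene | CC1=CC[C@@H](CC1)C(=C)CCC=C | intermediate
4 | (3R)-3-(hexa-1,5-dien-2-yl)-6-oxoheptanal | O=CC[C@@H](CCC(C)=O)C(=C)CCC=C | intermediate
5 | (5R)-5-(hexa-1,5-dien-2-yl)-7,7-dimethoxyheptan-2-one | COC(OC)C[C@@H](CCC(C)=O)C(=C)CCC=C | intermediate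
6 | (5R)-7,7-dimethoxy-5-(6-methylhepta-1,5-dien-2-yl)heptan-2-one | COC(OC)C[C@@H](CCC(C)=O)C(=C)CCC=C(C)C | intermediate
7 | diethyl (5R)-7,7-dimethoxy-5-(6-methylhepta-1,5-dien-2-yl)hept-1-en-2-yl phosphate | COC(OC)C[C@@H](CCC(=C)OP(=O)(OCC)OCC)C(=C)CCC=C(C)C | intermediate
8 | (5R)-7,7-dimethoxy-5-(6-methylhepta-1,5-dien-2-yl)hept-1-yne | COC(OC)C[C@@H](CCC#C)C(=C)CCC=C(C)C | intermediate
9 | [(1E,5R)-7,7-dimethoxy-2-methyl-5-(6-methylhepta-1,5-dien-2-yl)hept-1-en-1-yl]dimethylalane | COC(OC)C[C@@H](CC/C(C)=C/[Al](C)C)C(=C)CCC=C(C)C | intermediate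
10 | lithium butyl[(1E,5R)-7,7-dimethoxy-2-methyl-5-(6-methylhepta-1,5-dien-2-yl)hept-1-en-1-yl]dimethylalanate | COC(OC)C[C@@H](CC/C(C)=C/[Al-](C)(C)CCCC)C(=C)CCC=C(C)C.[Li+] | intermediate
11 | (3E,7R)-9,9-dimethoxy-4-methyl-7-(6-methylhepta-1,5-dien-2-yl)non-3-en-1-ol | COC(OC)C[C@@H](CC/C(C)=C/CCO)C(=C)CCC=C(C)C | intermediate
12 | (3E,7R)-1-bromo-9,9-dimethoxy-4-methyl-7-(6-methylhepta-1,5-dien-2-yl)non-3-ene | COC(OC)C[C@@H](CC/C(C)=C/CCBr)C(=C)CCC=C(C)C | intermediate
13 | [(3E,7R)-9,9-dimethoxy-4-methyl-7-(6-methylhepta-1,5-dien-2-yl)non-3-en-1-yl]magnesium bromide | COC(OC)C[C@@H](CC/C(C)=C/CC[Mg]Br)C(=C)CCC=C(C)C | intermediate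
14 | [(3E,7R)-9,9-dimethoxy-4-methyl-7-(6-methylhepta-1,5-dien-2-yl)non-3-en-1-yl]copper (MgBr2 complex) | COC(OC)C[C@@H](CC/C(C)=C/CC[Cu])C(=C)CCC=C(C)C | intermediate
15 | [(1Z,5E,9R)-11,11-dimethoxy-2,6-dimethyl-9-(6-methylhepta-1,5-dien-2-yl)undeca-1,5-dien-1-yl]copper | COC(OC)C[C@@H](CC/C(C)=C/CC/C(C)=C\[Cu])C(=C)CCC=C(C)C | intermediate
16 | (1Z,5E,9R)-1-iodo-11,11-dimethoxy-2,6-dimethyl-9-(6-methylhepta-1,5-dien-2-yl)undeca-1,5-diene | COC(OC)C[C@@H](CC/C(C)=C/CC/C(C)=C\I)C(=C)CCC=C(C)C | intermediate
17 | (3R,6E,10Z)-11-iodo-6,10-dimethyl-3-(6-methylhepta-1,5-dien-2-yl)undeca-6,10-dienal | O=CC[C@@H](CC/C(C)=C/CC/C(C)=C\I)C(=C)CCC=C(C)C | intermediate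
18 | (3E)-3-[(3R,6E,10Z)-11-iodo-6,10-dimethyl-3-(6-methylhepta-1,5-dien-2-yl)undeca-6,10-dien-1-ylidene]oxolan-2-one | O=C1OCC/C1=C\C[C@@H](CC/C(C)=C/CC/C(C)=C\I)C(=C)CCC=C(C)C | intermediate
19 | potassium (2E,5R,8E,12Z)-2-(2-hydroxyethyl)-13-iodo-8,12-dimethyl-5-(6-methylhepta-1,5-dien-2-yl)trideca-2,8,12-trienoate | [K+].[O-]C(=O)/C(CCO)=C/C[C@@H](CC/C(C)=C/CC/C(C)=C\I)C(=C)CCC=C(C)C | intermediate
20 | methyl (2E,5R,8E,12Z)-2-(2-hydroxyethyl)-13-iodo-8,12-dimethyl-5-(6-methylhepta-1,5-dien-2-yl)trideca-2,8,12-trienoate | COC(=O)/C(CCO)=C/C[C@@H](CC/C(C)=C/CC/C(C)=C\I)C(=C)CCC=C(C)C | intermediate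
21 | methyl (2E,5R,8E,12Z)-13-iodo-2-(2-iodoethyl)-8,12-dimethyl-5-(6-methylhepta-1,5-dien-2-yl)trideca-2,8,12-trienoate | COC(=O)/C(CCI)=C/C[C@@H](CC/C(C)=C/CC/C(C)=C\I)C(=C)CCC=C(C)C | intermediate
22 | methyl (2E,5R,8E,12Z)-13-iodo-2-[2-(iodozincio)ethyl]-8,12-dimethyl-5-(6-methylhepta-1,5-dien-2-yl)trideca-2,8,12-trienoate | COC(=O)/C(CC[Zn]I)=C/C[C@@H](CC/C(C)=C/CC/C(C)=C\I)C(=C)CCC=C(C)C | intermediate
23 | methyl (1E,4R,7E,11Z)-7,11-dimethyl-4-(6-methylhepta-1,5-dien-2-yl)cyclotetradeca-1,7,11-triene-1-carboxylate | C=C(CCC=C(C)C)[C@H]1C/C=C(/C(=O)OC)CC/C=C(/C)CC/C=C(\C)CC1 | intermediate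
24 | [(1E,4R,7E,11Z)-7,11-dimethyl-4-(6-methylhepta-1,5-dien-2-yl)cyclotetradeca-1,7,11-trien-1-yl]methanol | C=C(CCC=C(C)C)[C@H]1C/C=C(/CO)CC/C=C(/C)CC/C=C(\C)CC1 | target

**Step count and risks**

Total step count: 13. Longest linear sequence: 13 steps (1 to 24).

Step 12 (macrocyclic Negishi coupling). The ring closure may be overtaken by intermolecular coupling (oligomer formation), the organozinc 22 may be protonated during the long addition, or β-hydride elimination may intervene at the alkylpalladium stage. Fallback: starting again from bis-iodide 21, the same C12–C13 bond would be made without any preformed organometallic by nickel-catalysed reductive cross-electrophile coupling (NiBr2(dme), 4,4'-di-tert-butyl-2,2'-bipyridine, Mn powder, DMA, slow addition of 21, rt). The alkenyl iodide adds to low-valent nickel with retention and the primary iodide enters as a radical captured at nickel, a known way to join alkenyl and primary alkyl halides with retention of alkene geometry. It passes through no new isolable compound (F0) and returns to the route at macrocyclic ester 23.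

Step 7 (carbocupration of propyne). The Grignard stage may suffer Wurtz-type dimerisation or incomplete magnesium insertion, and the alkyl- and alkenylcopper species may decompose thermally before propyne insertion and iodinolysis are complete. Fallback: propyne would be converted by syn-bromoboration with BBr3 into (Z)-dibromo(2-bromoprop-1-en-1-yl)borane F1 and then with pinacol into (Z)-2-(2-bromoprop-1-en-1-yl)-4,4,5,5-tetramethyl-1,3,2-dioxaborolane F2. Bromide 12 would be taken with Zn dust (I2 cat., DMA, 70 °C) to [(3E,7R)-9,9-dimethoxy-4-methyl-7-(6-methylhepta-1,5-dien-2-yl)non-3-en-1-yl]zinc bromide F3 and joined to F2 at its carbon–bromine bond by Negishi coupling (Pd[P(t-Bu)3]2, THF). This should give 2-[(1Z,5E,9R)-11,11-dimethoxy-2,6-dimethyl-9-(6-methylhepta-1,5-dien-2-yl)undeca-1,5-dien-1-yl]-4,4,5,5-tetramethyl-1,3,2-dioxaborolane F4 with the chain cis to boron. Iododeboronation with retention (NaOH, I2, THF/H2O) would return to alkenyl iodide 16.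

Step 2 (chemoselective ozonolysis and acetalisation). Ozone may also attack the 1,1-disubstituted or terminal alkene (over-oxidation), or the two carbonyl groups may be incompletely differentiated (ketal formation at the ketone). Fallback: from triene 3, epoxidation with mCPBA (CH2Cl2, NaHCO3, 0 °C), selective for the trisubstituted ring alkene, would give (4R)-4-(hexa-1,5-dien-2-yl)-1-methyl-7-oxabicyclo[4.1.0]heptane F5 as a mixture of epoxide diastereomers. H5IO6 (THF/H2O, 0 °C) would cleave it to keto aldehyde 4, now isolated, and aldehyde-selective acetalisation (HC(OMe)3, MeOH, CeCl3·7H2O) would return to keto acetal 5.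

Further compounds
F0 | step 12 | none | none
F1 | step 7 | (Z)-dibromo(2-bromoprop-1-en-1-yl)borane | C/C(Br)=C/B(Br)Br
F2 | step 7 | (Z)-2-(2-bromoprop-1-en-1-yl)-4,4,5,5-tetramethyl-1,3,2-dioxaborolane | C/C(Br)=C/B1OC(C)(C)C(C)(C)O1
F3 | step 7 | [(3E,7R)-9,9-dimethoxy-4-methyl-7-(6-methylhepta-1,5-dien-2-yl)non-3-en-1-yl]zinc bromide | COC(OC)C[C@@H](CC/C(C)=C/CC[Zn]Br)C(=C)CCC=C(C)C
F4 | step 7 | 2-[(1Z,5E,9R)-11,11-dimethoxy-2,6-dimethyl-9-(6-methylhepta-1,5-dien-2-yl)undeca-1,5-dien-1-yl]-4,4,5,5-tetramethyl-1,3,2-dioxaborolane | COC(OC)C[C@@H](CC/C(C)=C/CC/C(C)=C\B1OC(C)(C)C(C)(C)O1)C(=C)CCC=C(C)C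
F5 | step 2 | (4R)-4-(hexa-1,5-dien-2-yl)-1-methyl-7-oxabicyclo[4.1.0]heptane | CC12OC1C[C@@H](CC2)C(=C)CCC=C
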